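## Retrosynthetic overview

1. The oxolane ring is closed last: the side-chain hydroxyl opens the dienyl-activated carbon of an (S,S)-epoxide (5-endo), and that epoxide comes from a reagent-controlled epoxidation of the distal alkene of the complete trienyl isocoumarin (polyene → epoxide → cyclic ether, as in the presumed biosynthesis).
2. The pyranone ring is closed before that by enol-lactonization of an aryl benzyl ketone ester, made by Claisen-type acylation of a laterally lithiated chloro-orsellinate with a trienyl Weinreb amide (chain extension, then O-acyl release, as on the polyketide synthase).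
3. The Weinreb amide comes from an HWE reaction of a hydroxy dienal, itself from cross-metathesis of (R)-pent-4-en-2-ol (source of the methyl-bearing stereocentre) with sorbaldehyde.
4. The arene comes from methyl orsellinate by ring chlorination (before any polyene exists) and MOM protection.
5. Ring order: benzene ring bought, pyranone ring in step 5, oxolane ring in step 6.

Assumption: (R)-pent-4-en-2-ol, methyl orsellinate, sorbaldehyde, the Weinreb phosphonate and the L-series Shi ketone (used in catalytic amount) are taken as catalogue chemicals.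

Side-chain locants are primed; C1′ is bonded to C3 of the isocoumarin.

## Route

Step 1
Reactants: 1 methyl 2,4-dihydroxy-6-methylbenzoate (methyl orsellinate)
Product: 2 methyl 3-chloro-4,6-dihydroxy-2-methylbenzoate
Conditions: SO2Cl2 (1.05 equiv), Et2O, 0 °C to rt
Reagents that add atoms: sulfuryl chloride, O=S(=O)(Cl)Cl
Why: Electrophilic aromatic chlorination goes mainly to the ring position ortho to the free 4-OH and para to the chelated 2-OH (the site also taken in orcylaldehyde and resorcylate macrolide chlorinations), and the minor 3-chloro and dichloro products are removed by crystallization.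

Step 2
Reactants: 2 methyl 3-chloro-4,6-dihydroxy-2-methylbenzoate
Product: 3 methyl 3-chloro-4,6-bis(methoxymethoxy)-2-methylbenzoate
Conditions: NaH (2.6 equiv), MOMCl (2.6 equiv), DMF, 0 °C to rt
Reagents that add atoms: chloromethyl methyl ether, COCCl
Why: Williamson etherification of both sodium phenoxides (NaH is needed to break the hydrogen bond of the 2-OH) gives acetal ethers that survive LiN(i-Pr)2 and the basic oxidant used later.

Step 3
Reactants: 4 (2R)-pent-4-en-2-ol; 5 (2E,4E)-hexa-2,4-dienal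
Product: 6 (2E,4E,7R)-7-hydroxyocta-2,4-dienal
Conditions: second-generation Hoveyda–Grubbs catalyst RuCl2(H2IMes)(=CH-C6H4-2-O-i-Pr) (5 mol %), 5 (3 equiv), CH2Cl2, 40 °C
Reagents that add atoms: none
Why: Olefin cross-metathesis takes place at the distal C4=C5 bond of the dienal because the enal C2=C3 bond is electron-poor toward the ruthenium carbene, releases propene and gives the E-alkene under thermodynamic control, while the carbinol centre of 4 is not involved.

Step 4
Reactants: 6 (2E,4E,7R)-7-hydroxyocta-2,4-dienal; 7 diethyl [2-(methoxy(methyl)amino)-2-oxoethyl]phosphonate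
Product: 8 (2E,4E,6E,9R)-9-hydroxy-N-methoxy-N-methyldeca-2,4,6-trienamide
Conditions: LiCl (1.5 equiv), DBU (1.3 equiv), MeCN, 0 °C to rt
Reagents that add atoms: none
Why: Horner–Wadsworth–Emmons olefination under Masamune–Roush conditions gives the E-enamide from the stabilized phosphonate, and the mild amine base leaves the free alcohol and the dienal untouched.

Step 5
Reactants: 3 methyl 3-chloro-4,6-bis(methoxymethoxy)-2-methylbenzoate; 8 (2E,4E,6E,9R)-9-hydroxy-N-methoxy-N-methyldeca-2,4,6-trienamide
Product: 10 5-chloro-3-[(1E,3E,5E,8R)-8-hydroxynona-1,3,5-trien-1-yl]-6,8-bis(methoxymethoxy)-1H-isochromen-1-one, via keto ester 9 (not isolated)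
Conditions: 3 (1.2 equiv), LiN(i-Pr)2 (2.4 equiv), THF, −78 °C; add 8 premixed with LiN(i-Pr)2 (1.0 equiv), −78 °C, 1 h; AcOH; crude, DBU (0.3 equiv), PhMe, 60 °C
Reagents that add atoms: none
Why: Lateral lithiation of the toluate gives a dienolate that attacks the Weinreb amide at the carbonyl carbon (Claisen-type acylation, which unsaturated Weinreb amides are known to undergo with chlorinated bis(alkoxymethyl) toluate anions in preference to conjugate addition), and the enol of the resulting benzyl ketone then acylates on oxygen at the ortho ester (base-catalysed enol-lactonization with loss of methanol) to close the pyranone ring without touching the remote carbinol.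

Step 6
Reactants: 10 5-chloro-3-[(1E,3E,5E,8R)-8-hydroxynona-1,3,5-trien-1-yl]-6,8-bis(methoxymethoxy)-1H-isochromen-1-one
Product: 12 5-chloro-3-{(1E,3E)-4-[(2R,3S,5R)-3-hydroxy-5-methyloxolan-2-yl]buta-1,3-dien-1-yl}-6,8-bis(methoxymethoxy)-1H-isochromen-1-one, via hydroxy epoxide 11 (not isolated)
Conditions: L-series Shi ketone (1,2:4,5-di-O-isopropylidene-β-L-erythro-2,3-hexodiulo-2,6-pyranose, 30 mol %), 2KHSO5·KHSO4·K2SO4 (1.3 equiv KHSO5), K2CO3, Bu4NHSO4 (cat), aq Na2B4O7/Na2H2(EDTA) buffer, MeCN–CH2(OMe)2 1:2, 0 °C; extract; camphorsulfonic acid (5 mol %), CH2Cl2, 0 °C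
Reagents that add atoms: potassium peroxymonosulfate, [K+].[O-]S(=O)(=O)OO
Why: Shi asymmetric epoxidation by the chiral dioxirane picks the distal C5′=C6′ alkene, which is the most electron-rich and least hindered of the three because the inner two are conjugated to the electron-poor isocoumarin, and reagent control by the L-series ketone gives the (S,S)-trans-epoxide, whose dienyl-activated carbon is then opened with inversion by the C8′ hydroxyl in an acid-catalysed 5-endo epoxide-opening cyclization (π-activated endo opening of a vinyl epoxide), so that C3 (S) keeps the epoxide oxygen, C2 (R) is set by the inversion and C5 (R) comes unchanged from 4.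

Step 7
Reactants: 12 5-chloro-3-{(1E,3E)-4-[(2R,3S,5R)-3-hydroxy-5-methyloxolan-2-yl]buta-1,3-dien-1-yl}-6,8-bis(methoxymethoxy)-1H-isochromen-1-one
Product: 13 5-chloro-6,8-dihydroxy-3-{(1E,3E)-4-[(2R,3S,5R)-3-hydroxy-5-methyloxolan-2-yl]buta-1,3-dien-1-yl}-1H-isochromen-1-one
Conditions: NaHSO4·SiO2, CH2Cl2, rt
Reagents that add atoms: none
Why: Acid-catalysed hydrolysis of the two phenolic formaldehyde acetals on the solid acid is fast because both phenols are good leaving groups (one chelated to the lactone carbonyl and one para to it), so it is complete at room temperature in a non-nucleophilic solvent before the dienyl oxolane can ionize, and no stereocentre is touched.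

## Compound list

1 | methyl 2,4-dihydroxy-6-methylbenzoate (methyl orsellinate) | COC(=O)c1c(C)cc(O)cc1O | starting material
2 | methyl 3-chloro-4,6-dihydroxy-2-methylbenzoate | COC(=O)c1c(C)c(Cl)c(O)cc1O | intermediate
3 | methyl 3-chloro-4,6-bis(methoxymethoxy)-2-methylbenzoate | COC(=O)c1c(C)c(Cl)c(OCOC)cc1OCOC | intermediate
4 | (2R)-pent-4-en-2-ol | C[C@@H](O)CC=C | starting material
5 | (2E,4E)-hexa-2,4-dienal (sorbaldehyde) | C/C=C/C=C/C=O | starting material
6 | (2E,4E,7R)-7-hydroxyocta-2,4-dienal | C[C@@H](O)C/C=C/C=C/C=O | intermediate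
7 | diethyl [2-(methoxy(methyl)amino)-2-oxoethyl]phosphonate | CCOP(=O)(CC(=O)N(C)OC)OCC | starting material
8 | (2E,4E,6E,9R)-9-hydroxy-N-methoxy-N-methyldeca-2,4,6-trienamide | C[C@@H](O)C/C=C/C=C/C=C/C(=O)N(C)OC | intermediate
9 | methyl 3-chloro-2-[(3E,5E,7E,10R)-10-hydroxy-2-oxoundeca-3,5,7-trien-1-yl]-4,6-bis(methoxymethoxy)benzoate | COC(=O)c1c(CC(=O)/C=C/C=C/C=C/C[C@@H](C)O)c(Cl)c(OCOC)cc1OCOC | intermediate
10 | 5-chloro-3-[(1E,3E,5E,8R)-8-hydroxynona-1,3,5-trien-1-yl]-6,8-bis(methoxymethoxy)-1H-isochromen-1-one | C[C@@H](O)C/C=C/C=C/C=C/c1cc2c(Cl)c(OCOC)cc(OCOC)c2c(=O)o1 | intermediate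
11 | 5-chloro-3-{(1E,3E)-4-[(2S,3S)-3-[(2R)-2-hydroxypropyl]oxiran-2-yl]buta-1,3-dien-1-yl}-6,8-bis(methoxymethoxy)-1H-isochromen-1-one | C[C@@H](O)C[C@@H]1O[C@H]1/C=C/C=C/c1cc2c(Cl)c(OCOC)cc(OCOC)c2c(=O)o1 | intermediate
12 | 5-chloro-3-{(1E,3E)-4-[(2R,3S,5R)-3-hydroxy-5-methyloxolan-2-yl]buta-1,3-dien-1-yl}-6,8-bis(methoxymethoxy)-1H-isochromen-1-one | C[C@@H]1C[C@H](O)[C@@H](/C=C/C=C/c2cc3c(Cl)c(OCOC)cc(OCOC)c3c(=O)o2)O1 | intermediate
13 | 5-chloro-6,8-dihydroxy-3-{(1E,3E)-4-[(2R,3S,5R)-3-hydroxy-5-methyloxolan-2-yl]buta-1,3-dien-1-yl}-1H-isochromen-1-one | C[C@@H]1C[C@H](O)[C@@H](/C=C/C=C/c2cc3c(Cl)c(O)cc(O)c3c(=O)o2)O1 | target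

## Step count

Total step count: 7.
Longest linear sequence: 5 steps (steps 1, 2, 5, 6, 7 from 1; the branch 4 → 6 → 8 joins at step 5 and is equally long).

## Steps most likely to fail, with fallbacks

**Step 6 (late-stage epoxidation and 5-endo closure).** The dioxirane may attack an inner alkene or epoxidize twice, and the dienyl epoxide may ionize and lose the C2 configuration. The fallback moves the same ring-forming sequence one stage earlier, setting out from 8, where the distal alkene is the only one not deactivated by the amide. The same Shi epoxidation gives the hydroxy epoxy dienamide F1, which closes under camphorsulfonic acid to the oxolanyl dienamide F2. The lithium alkoxide of F2 is acylated by lithiated 3 (LiN(i-Pr)2, THF, −78 °C) to the oxolanyl keto ester F3. F3 is lactonized under the mildest base that works (DBU 0.1 equiv, PhMe, rt, to spare the base-sensitive C2), which returns to the route at 12.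

**Step 5 (acylation of the toluate anion by the trienyl Weinreb amide).** Conjugate addition or deprotonation of the CH2 next to the triene may win over carbonyl attack. The fallback sets out from 3 and builds the pyranone ring first on a saturated acyl donor. Lithiated 3 and N-methoxy-N-methylacetamide give the methyl ketone ester F4, which lactonizes (DBU, PhMe, 60 °C) to the 3-methylisocoumarin F5. The C3 methyl group, a vinylogous toluate position, is metalated (LiN(i-Pr)2 2.2 equiv, THF, −78 °C) and trapped with ClP(O)(OEt)2 to give the isocoumarinylmethyl phosphonate F6. An HWE reaction of F6 with dienal 6 (LiN(SiMe3)2 2.1 equiv, THF, −78 to 0 °C) returns to the route at 10.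

**Step 7 (acid removal of the MOM groups from the finished dienyl oxolane).** The acid may open or epimerize the dienyl ether at C2. The fallback sets out from 10 and changes the protecting groups so that the last step is a fluoride desilylation. The MOM groups are removed from the acid-tolerant triene 10 (NaHSO4·SiO2, CH2Cl2, rt) to give the triene diphenol F7. Only the two phenols are silylated (i-Pr3SiCl, imidazole, DMF, 0 °C; the secondary alcohol is too hindered for this chloride) to give the bis(silyl ether) F8. The epoxidation and acid closure of step 6 then lead through the silylated hydroxy epoxide F9 to the silylated oxolane F10. Bu4NF buffered with AcOH (THF, 0 °C) returns to the route at 13.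

## Further compounds

F1 | step 6 | (2E,4E)-5-{(2S,3S)-3-[(2R)-2-hydroxypropyl]oxiran-2-yl}-N-methoxy-N-methylpenta-2,4-dienamide | C[C@@H](O)C[C@@H]1O[C@H]1/C=C/C=C/C(=O)N(C)OC
F2 | step 6 | (2E,4E)-5-[(2R,3S,5R)-3-hydroxy-5-methyloxolan-2-yl]-N-methoxy-N-methylpenta-2,4-dienamide | C[C@@H]1C[C@H](O)[C@@H](/C=C/C=C/C(=O)N(C)OC)O1
F3 | step 6 | methyl 3-chloro-2-{(3E,5E)-6-[(2R,3S,5R)-3-hydroxy-5-methyloxolan-2-yl]-2-oxohexa-3,5-dien-1-yl}-4,6-bis(methoxymethoxy)benzoate | C[C@@H]1C[C@H](O)[C@@H](/C=C/C=C/C(=O)Cc2c(Cl)c(OCOC)cc(OCOC)c2C(=O)OC)O1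
F4 | step 5 | methyl 3-chloro-4,6-bis(methoxymethoxy)-2-(2-oxopropyl)benzoate | COC(=O)c1c(CC(C)=O)c(Cl)c(OCOC)cc1OCOC
F5 | step 5 | 5-chloro-6,8-bis(methoxymethoxy)-3-methyl-1H-isochromen-1-one | Cc1cc2c(Cl)c(OCOC)cc(OCOC)c2c(=O)o1
F6 | step 5 | diethyl {[5-chloro-6,8-bis(methoxymethoxy)-1-oxo-1H-isochromen-3-yl]methyl}phosphonate | CCOP(=O)(Cc1cc2c(Cl)c(OCOC)cc(OCOC)c2c(=O)o1)OCC
F7 | step 7 | 5-chloro-6,8-dihydroxy-3-[(1E,3E,5E,8R)-8-hydroxynona-1,3,5-trien-1-yl]-1H-isochromen-1-one | C[C@@H](O)C/C=C/C=C/C=C/c1cc2c(Cl)c(O)cc(O)c2c(=O)o1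
F8 | step 7 | 5-chloro-3-[(1E,3E,5E,8R)-8-hydroxynona-1,3,5-trien-1-yl]-6,8-bis[(triisopropylsilyl)oxy]-1H-isochromen-1-one | C[C@@H](O)C/C=C/C=C/C=C/c1cc2c(Cl)c(O[Si](C(C)C)(C(C)C)C(C)C)cc(O[Si](C(C)C)(C(C)C)C(C)C)c2c(=O)o1
F9 | step 7 | 5-chloro-3-{(1E,3E)-4-[(2S,3S)-3-[(2R)-2-hydroxypropyl]oxiran-2-yl]buta-1,3-dien-1-yl}-6,8-bis[(triisopropylsilyl)oxy]-1H-isochromen-1-one | C[C@@H](O)C[C@@H]1O[C@H]1/C=C/C=C/c1cc2c(Cl)c(O[Si](C(C)C)(C(C)C)C(C)C)cc(O[Si](C(C)C)(C(C)C)C(C)C)c2c(=O)o1
F10 | step 7 | 5-chloro-3-{(1E,3E)-4-[(2R,3S,5R)-3-hydroxy-5-methyloxolan-2-yl]buta-1,3-dien-1-yl}-6,8-bis[(triisopropylsilyl)oxy]-1H-isochromen-1-one | C[C@@H]1C[C@H](O)[C@@H](/C=C/C=C/c2cc3c(Cl)c(O[Si](C(C)C)(C(C)C)C(C)C)cc(O[Si](C(C)C)(C(C)C)C(C)C)c3c(=O)o2)O1
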